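**Target (18):** 2-[(2R)-5-[(3E,7E)-4,8,12-trimethyltrideca-3,7,11-trien-1-yl]-3,6-dihydro-2H-pyran-2-yl]prop-2-enoic acid, C24H36O3. Locants used below: ring O1, C2 (stereocentre), C3H2, C4H=C5, C6H2; Cα is the acrylic α-carbon; the chain is C1′–C13′.

## The problem

The ring is a 3,6-dihydro-2H-pyran that carries a 1-carboxyvinyl group at C2 and a homofarnesyl chain at C5. This 2,5-pattern is the opposite of the 2,4-pattern that a carbonyl compound and a 2-substituted diene give (hetero-Diels–Alder or Prins logic). The ring therefore has to be closed from an open chain in which C3 and C6 are cis on the trisubstituted C4=C5 bond. C2 is the only stereocentre, so nothing in the molecule can relay its configuration. It is also a carbinol carbon of Morita–Baylis–Hillman type, for which direct catalytic asymmetric construction from an enolisable aldehyde is unreliable.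

The feature that makes the key step possible is that C2 is both the oxygen-bearing ring atom and one terminus of the allyl unit C2–Cα(CO2H)=CH2. The ring bond O1–C2 is thus an allylic C–O bond of a 2-carboxyallyl system. Its palladium π-allyl complex has an unsubstituted CH2 terminus through which the two faces of C2 can equilibrate. O1 is held five atoms away (C6–C5=C4–C3) by a cis olefin, which suits a six-membered closure.

The bond C1′–C2′ joins a CH2 next to C5 to the CH2 of a farnesyl unit, so the whole chain with both E olefins can come from (2E,6E)-farnesyl bromide. Sensitive groups are: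
- the three trisubstituted chain olefins (acid-induced cation–olefin cyclisation, electrophilic oxidants);
- the acrylic acid (Michael acceptor);
- the doubly allylic ether O1 (SN2′ expulsion after addition to the acrylate);
- any β,γ-unsaturated carbonyl intermediate (migration into conjugation).

## Retrosynthesis

**18 ⇒ 17.** Only the ester O–CH3 bond is cut. The acid is carried as the methyl ester because a free carboxylate would compete with O1 as a nucleophile in the palladium step. The forward reaction must be a saponification that leaves the allylic ether and C2 untouched.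

**17 ⇒ 16 (key cut, O1–C2).** The neighbouring cuts, O1–C6 (Williamson or allylic substitution at a CH2) and C4=C5 (metathesis), both leave C2 to be made enantiopure beforehand as a Morita–Baylis–Hillman carbinol. O1–C2 is the one ring bond that is attached to the stereocentre and allylic to the acrylate. Closing it through a π-allyl palladium complex makes ring and stereocentre together, from racemic carbonate 16. Precursor 16 is acyclic and racemic; its only stereochemical demand is the C4=C5 geometry. The forward reaction must be enantioselective, must attack C2 and not the CH2 terminus, and must outrun elimination.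

**16 ⇒ 15 ⇒ 14.** No skeletal bond is cut. The secondary hydroxyl is activated as a tert-butyl carbonate while the primary oxygen is still a PMB ether; the PMB group is then removed oxidatively. This order is forced because the primary hydroxyl would otherwise be acylated first.

**14 ⇒ 11 + 12 (C2–Cα).** This is the Morita–Baylis–Hillman disconnection. The amine-catalysed reaction is slow and basic and would move C4=C5 of aldehyde 11 into conjugation, so the acrylate α-anion is delivered as the preformed vinylalane 13 from methyl propiolate 12. No stereocontrol is asked for, since the key step wants the racemate.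

**11 ⇒ 10 ⇒ 7 + 8 (C4=C5).** A Wittig reaction of the α-alkoxy ketone 7 with the non-stabilised ylide 9 from salt 8 is chosen. The α-oxygen directs the incoming chain cis to the CH2O group, which is the geometry the ring needs. Cuts at C3–C4 or C5–C1′ would need a stereodefined trisubstituted vinyl metal. The aldehyde travels as a dioxolane (10).

**7 ⇒ 3 + 4, 3 ⇒ 1 + 2 (C1′–C2′ and C6–O1).** Acetoacetic ester alkylation of 3 with farnesyl bromide 4, then decarboxylation (via 5 and 6), gives ketone 7 with both E olefins bought in. The oxygen that ends as O1 is introduced with 4-methoxybenzyl alcohol 2 by displacement on chloro keto ester 1. All precursors are commercial.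

## Roads not taken

**Alternative 1:** (the most obvious) cut C4=C5 by ring-closing metathesis and O1–C6 by O-alkylation. The (R)-carbinol A1 would be alkylated with allylic bromide A2 to the ether A3, and metathesis would give 17. The chosen plan is better for four reasons. A1 must be made enantiopure before the ring exists, from but-3-enal (as prone to conjugation as 11), by a stoichiometric chiral reagent or a resolution. Base-mediated O-alkylation of a Morita–Baylis–Hillman alcohol competes with retro-aldol cleavage and SN2′ transposition. The metathesis catalyst must pick two olefins out of six, one an acrylate. A2 costs extra steps from 4, and the stereocentre is only carried through the ring-forming step, not created in it.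

**Alternative 2:** cut O1–C6 and C2–C3 together, as a hetero-Diels–Alder reaction of β-springene A4 with a glyoxylate ester under a chiral Lewis acid. The diene terminus next to the substituted carbon is the nucleophilic one and bonds to the carbonyl carbon, so the 4-substituted ester A5 is the expected adduct. The orientation needed here is the disfavoured one. Carbonyl-ene reaction at the allylic positions of A4 competes, A4 is not commercial, and an ester at C2 is several steps from the 1-carboxyvinyl group.

**Alternative 3:** cut O1–C2 and C2–C3 as a [2,3]-sigmatropic ring expansion. The racemic vinyl oxirane A6 and the metal carbene from ethyl diazoacetate would give an oxonium ylide that rearranges to ester A7, with the correct 2,5-pattern and a cis ring olefin by mechanism. The chosen plan is better because the configuration at C2 would depend on a catalyst-bound ylide rearranging before it dissociates, and on matched and mismatched pairs of racemic A6. The electron-rich chain olefins would also compete for the carbene. A7 would still have to pass through methyl ketone A8 and enol triflate A9 (carbonylation, hydrolysis) to reach 18, against one step after the key event in the chosen plan.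

Key step: step 8

Assumption: the (R,R)-antipode of the ligand is written for step 8; which antipode delivers (2R)-17 in this tethered closure cannot be derived with certainty from the usual model for the ligand, both antipodes are commercial, and the one that gives the (2R)-product is the one to be used.

Remark: catalyst-bound species (the π-allyl palladium complex of step 8) are described in the Why line and carry no compound number.

## Route

Step 1
Reactants: 1 ethyl 4-chloro-3-oxobutanoate; 2 4-methoxybenzyl alcohol
Product: 3 ethyl 4-[(4-methoxybenzyl)oxy]-3-oxobutanoate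
Conditions: NaH (2.2 equiv), THF, 0 °C → rt; aq. NH4Cl work-up
Reagents that add atoms: none
Why: Williamson-type ether synthesis; the second equivalent of base keeps the keto ester as its enolate, which prevents self-condensation while the alkoxide of 2 displaces the γ-chloride.

Step 2
Reactants: 3 ethyl 4-[(4-methoxybenzyl)oxy]-3-oxobutanoate; 4 (2E,6E)-1-bromo-3,7,11-trimethyldodeca-2,6,10-triene (farnesyl bromide)
Product: 7 (5E,9E)-1-[(4-methoxybenzyl)oxy]-6,10,14-trimethylpentadeca-5,9,13-trien-2-one, via alkylated keto ester 5 (not isolated), via keto acid 6 (not isolated)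
Conditions: NaH, THF, 0 °C → rt; then 2 M NaOH, EtOH, 40 °C; then AcOH (excess), 60 °C
Reagents that add atoms: none
Why: Acetoacetic ester synthesis; the stabilised enolate of 3 attacks the primary allylic bromide at carbon (SN2, both E olefins untouched), and ketonic hydrolysis followed by decarboxylation of keto acid 6 removes the ester carbon, so the transient stereocentre of 5 is of no consequence.

Step 3
Reactants: 7 (5E,9E)-1-[(4-methoxybenzyl)oxy]-6,10,14-trimethylpentadeca-5,9,13-trien-2-one; 8 [2-(1,3-dioxolan-2-yl)ethyl]triphenylphosphonium bromide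
Product: 10 2-[(2Z,6E,10E)-3-{[(4-methoxybenzyl)oxy]methyl}-7,11,15-trimethylhexadeca-2,6,10,14-tetraen-1-yl]-1,3-dioxolane, via phosphorus ylide 9 (not isolated)
Conditions: 8, KHMDS, THF, −78 °C; then 7, −78 °C → rt
Reagents that add atoms: none
Why: Wittig olefination of an α-alkoxy ketone with a non-stabilised ylide under kinetic conditions, a combination known to place the new chain cis to the CH2OR group; this should set C4=C5 with C3 and C6 cis (2Z), the geometry the ring closure needs.

Step 4
Reactants: 10 2-[(2Z,6E,10E)-3-{[(4-methoxybenzyl)oxy]methyl}-7,11,15-trimethylhexadeca-2,6,10,14-tetraen-1-yl]-1,3-dioxolane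
Product: 11 (3Z,7E,11E)-4-{[(4-methoxybenzyl)oxy]methyl}-8,12,16-trimethylheptadeca-3,7,11,15-tetraenal
Conditions: 1 M HCl (aq)/THF, 0 °C → rt; crude aldehyde used at once
Reagents that add atoms: water, O
Why: Acid-catalysed acetal hydrolysis under dilute aqueous conditions that the PMB ether and the trisubstituted olefins tolerate; the β,γ-unsaturated aldehyde is neither stored nor chromatographed, to avoid migration of C4=C5 into conjugation.

Step 5
Reactants: 11 (3Z,7E,11E)-4-{[(4-methoxybenzyl)oxy]methyl}-8,12,16-trimethylheptadeca-3,7,11,15-tetraenal; 12 methyl propiolate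
Product: 14 methyl (5Z,9E,13E)-3-hydroxy-6-{[(4-methoxybenzyl)oxy]methyl}-10,14,18-trimethyl-2-methylidenenonadeca-5,9,13,17-tetraenoate (racemic), via vinylalane 13 (not isolated)
Conditions: 12, DIBAL-H, NMO, THF, 0 °C; then 11, 0 °C → rt; Rochelle salt work-up
Reagents that add atoms: none
Why: Vinylalumination; hydroalumination of the ynoate gives the α-aluminoacrylate 13, a non-basic equivalent of the Morita–Baylis–Hillman enolate that adds to the aldehyde faster than the aldehyde can enolise or conjugate; the carbinol centre is formed as the racemate on purpose.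

Step 6
Reactants: 14 methyl (5Z,9E,13E)-3-hydroxy-6-{[(4-methoxybenzyl)oxy]methyl}-10,14,18-trimethyl-2-methylidenenonadeca-5,9,13,17-tetraenoate (racemic)
Product: 15 methyl (5Z,9E,13E)-3-[(tert-butoxycarbonyl)oxy]-6-{[(4-methoxybenzyl)oxy]methyl}-10,14,18-trimethyl-2-methylidenenonadeca-5,9,13,17-tetraenoate (racemic)
Conditions: Boc2O, DMAP (cat.), CH2Cl2, 0 °C
Reagents that add atoms: di-tert-butyl dicarbonate, CC(C)(C)OC(=O)OC(=O)OC(C)(C)C
Why: DMAP-catalysed carbonate formation, the standard activation of Morita–Baylis–Hillman alcohols; the primary oxygen is still a PMB ether, so only the C2 hydroxyl can react.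

Step 7
Reactants: 15 methyl (5Z,9E,13E)-3-[(tert-butoxycarbonyl)oxy]-6-{[(4-methoxybenzyl)oxy]methyl}-10,14,18-trimethyl-2-methylidenenonadeca-5,9,13,17-tetraenoate (racemic)
Product: 16 methyl (5Z,9E,13E)-3-[(tert-butoxycarbonyl)oxy]-6-(hydroxymethyl)-10,14,18-trimethyl-2-methylidenenonadeca-5,9,13,17-tetraenoate (racemic)
Conditions: DDQ, CH2Cl2/pH 7 buffer, 0 °C
Reagents that add atoms: none
Why: Oxidative PMB cleavage (electron transfer from the anisyl ring, hydrolysis of the resulting oxocarbenium ion); under buffered conditions at 0 °C the carbonate, the acrylate and the isolated trisubstituted olefins should not be touched.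

Step 8
Reactants: 16 methyl (5Z,9E,13E)-3-[(tert-butoxycarbonyl)oxy]-6-(hydroxymethyl)-10,14,18-trimethyl-2-methylidenenonadeca-5,9,13,17-tetraenoate (racemic)
Product: 17 methyl 2-[(2R)-5-[(3E,7E)-4,8,12-trimethyltrideca-3,7,11-trien-1-yl]-3,6-dihydro-2H-pyran-2-yl]prop-2-enoate
Conditions: Pd2(dba)3·CHCl3 (2.5 mol%), N,N′-[(1R,2R)-cyclohexane-1,2-diyl]bis[2-(diphenylphosphanyl)benzamide] (7.5 mol%), CH2Cl2 (0.02 M), rt
Reagents that add atoms: none
Why: Tsuji–Trost-type allylic etherification run as a dynamic kinetic asymmetric transformation: Pd(0) ionises the allylic carbonate of either enantiomer of 16, CO2 and tert-butoxide are released, and a 2-(methoxycarbonyl)allyl palladium cation results whose termini are C2 and the exocyclic CH2. The two diastereomeric complexes (palladium on either face of C2) interconvert by π–σ–π isomerisation through the unsubstituted CH2 terminus, where the η1 form is a conjugated enoate and easily reached, so both enantiomers of 16 should drain through the faster-closing complex. tert-Butoxide deprotonates the primary allylic hydroxyl and O1 attacks C2 on the face opposite to palladium; the ring O1–C6–C5–C4–C3–C2 closes in the 6-exo mode (the allyl unit stays exocyclic), whereas attack at the CH2 terminus would need an eight-membered ring. C2 is the only stereocentre and is set by the chiral pocket of the ligand alone (catalyst control), as (2R). The closest known reaction types are the palladium-catalysed deracemisation of Morita–Baylis–Hillman carbonates with oxygen nucleophiles, which gives the branched ethers, and the asymmetric cyclisation of hydroxy allylic carbonates to 2-vinyl cyclic ethers with the same ligand family. The selectivity needed is substitution at C2 over loss of a C3 proton (conjugated triene ester); it is secured by the intramolecular six-ring closure, by the absence of added base and by high dilution, which also suppresses intermolecular etherification. Only the (5Z)-isomer of 16 can reach C2, so any (5E)-material from step 3 stays open-chain and is removed here.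

Step 9
Reactants: 17 methyl 2-[(2R)-5-[(3E,7E)-4,8,12-trimethyltrideca-3,7,11-trien-1-yl]-3,6-dihydro-2H-pyran-2-yl]prop-2-enoate
Product: 18 2-[(2R)-5-[(3E,7E)-4,8,12-trimethyltrideca-3,7,11-trien-1-yl]-3,6-dihydro-2H-pyran-2-yl]prop-2-enoic acid
Conditions: LiOH, THF/H2O, 0 °C → rt; then 0.5 M HCl to pH 4, 0 °C
Reagents that add atoms: lithium hydroxide, [Li+].[OH-]
Why: Saponification of the methyl ester; the C2–H is cross-conjugated to the ester and not acidified, so the stereocentre is not at risk, and methanol-free conditions with cold, mild acidification limit conjugate addition to the acrylate and protonation of the polyene.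

## Compound list

1 | ethyl 4-chloro-3-oxobutanoate | CCOC(=O)CC(=O)CCl | starting material
2 | 4-methoxybenzyl alcohol | COc1ccc(CO)cc1 | starting material
3 | ethyl 4-[(4-methoxybenzyl)oxy]-3-oxobutanoate | CCOC(=O)CC(=O)COCc1ccc(OC)cc1 | intermediate
4 | (2E,6E)-1-bromo-3,7,11-trimethyldodeca-2,6,10-triene | BrC/C=C(\C)CC/C=C(\C)CCC=C(C)C | starting material
5 | ethyl (4E,8E)-2-{2-[(4-methoxybenzyl)oxy]acetyl}-5,9,13-trimethyltetradeca-4,8,12-trienoate (racemic) | CCOC(=O)C(C/C=C(\C)CC/C=C(\C)CCC=C(C)C)C(=O)COCc1ccc(OC)cc1 | intermediate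
6 | (4E,8E)-2-{2-[(4-methoxybenzyl)oxy]acetyl}-5,9,13-trimethyltetradeca-4,8,12-trienoic acid (racemic) | OC(=O)C(C/C=C(\C)CC/C=C(\C)CCC=C(C)C)C(=O)COCc1ccc(OC)cc1 | intermediate
7 | (5E,9E)-1-[(4-methoxybenzyl)oxy]-6,10,14-trimethylpentadeca-5,9,13-trien-2-one | COc1ccc(COCC(=O)CC/C=C(\C)CC/C=C(\C)CCC=C(C)C)cc1 | intermediate
8 | [2-(1,3-dioxolan-2-yl)ethyl]triphenylphosphonium bromide | [Br-].c1ccc(cc1)[P+](CCC1OCCO1)(c1ccccc1)c1ccccc1 | starting material
9 | [2-(1,3-dioxolan-2-yl)ethylidene]triphenylphosphorane | c1ccc(cc1)P(=CCC1OCCO1)(c1ccccc1)c1ccccc1 | intermediate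
10 | 2-[(2Z,6E,10E)-3-{[(4-methoxybenzyl)oxy]methyl}-7,11,15-trimethylhexadeca-2,6,10,14-tetraen-1-yl]-1,3-dioxolane | COc1ccc(COC/C(CC/C=C(\C)CC/C=C(\C)CCC=C(C)C)=C\CC2OCCO2)cc1 | intermediate
11 | (3Z,7E,11E)-4-{[(4-methoxybenzyl)oxy]methyl}-8,12,16-trimethylheptadeca-3,7,11,15-tetraenal | COc1ccc(COC/C(CC/C=C(\C)CC/C=C(\C)CCC=C(C)C)=C\CC=O)cc1 | intermediate
12 | methyl propiolate | C#CC(=O)OC | starting material
13 | methyl 2-[bis(2-methylpropyl)alumanyl]prop-2-enoate | C=C(C(=O)OC)[Al](CC(C)C)CC(C)C | intermediate
14 | methyl (5Z,9E,13E)-3-hydroxy-6-{[(4-methoxybenzyl)oxy]methyl}-10,14,18-trimethyl-2-methylidenenonadeca-5,9,13,17-tetraenoate (racemic) | C=C(C(=O)OC)C(O)C/C=C(\COCc1ccc(OC)cc1)CC/C=C(\C)CC/C=C(\C)CCC=C(C)C | intermediate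
15 | methyl (5Z,9E,13E)-3-[(tert-butoxycarbonyl)oxy]-6-{[(4-methoxybenzyl)oxy]methyl}-10,14,18-trimethyl-2-methylidenenonadeca-5,9,13,17-tetraenoate (racemic) | C=C(C(=O)OC)C(OC(=O)OC(C)(C)C)C/C=C(\COCc1ccc(OC)cc1)CC/C=C(\C)CC/C=C(\C)CCC=C(C)C | intermediate
16 | methyl (5Z,9E,13E)-3-[(tert-butoxycarbonyl)oxy]-6-(hydroxymethyl)-10,14,18-trimethyl-2-methylidenenonadeca-5,9,13,17-tetraenoate (racemic) | C=C(C(=O)OC)C(OC(=O)OC(C)(C)C)C/C=C(\CO)CC/C=C(\C)CC/C=C(\C)CCC=C(C)C | intermediate
17 | methyl 2-[(2R)-5-[(3E,7E)-4,8,12-trimethyltrideca-3,7,11-trien-1-yl]-3,6-dihydro-2H-pyran-2-yl]prop-2-enoate | C=C(C(=O)OC)[C@H]1CC=C(CC/C=C(\C)CC/C=C(\C)CCC=C(C)C)CO1 | intermediate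
18 | 2-[(2R)-5-[(3E,7E)-4,8,12-trimethyltrideca-3,7,11-trien-1-yl]-3,6-dihydro-2H-pyran-2-yl]prop-2-enoic acid | C=C(C(=O)O)[C@H]1CC=C(CC/C=C(\C)CC/C=C(\C)CCC=C(C)C)CO1 | target

## Step count and least certain steps

Total: 9 steps. Longest linear sequence: 9 steps (1 or 2 to 18); 4, 8 and 12 enter at steps 2, 3 and 5.

**Step 8 (key step).** Three things may go wrong. A C3 proton may be lost from the π-allyl complex, giving the conjugated triene ester instead of C–O closure. Ring closure may outrun the π–σ–π equilibration, so that each enantiomer of 16 closes through its own complex and enantioselectivity falls. The sense of induction may be the opposite of the one assumed.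
Fallback, from 14 back to 17, with the stereocentre set before the ring and the other C–O bond closed: racemic 14 would be resolved by lipase-catalysed acylation with vinyl acetate, the enzyme chosen so that the (3S)-acetate F1 is formed and the unreacted (3R)-alcohol F2 is recovered. DDQ would then give the (3R)-diol F3. Mitsunobu cyclodehydration (PPh3, DIAD) would engage the less hindered primary allylic hydroxyl, so that the C2 oxygen closes the ring by SN2 at C6 with the C2 configuration untouched, giving 17.

**Step 3.** The cis-directing effect of the CH2OPMB group may be too weak when the other ketone substituent is a long primary chain and not a methyl group, giving poor geometric selectivity. Enolisation of 7 by the ylide may limit conversion.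
Fallback, from 4 back to 11, with the geometry enforced by a ring (it also bypasses step 4): farnesyl bromide 4 would alkylate the dianion of 2-methylprop-2-en-1-ol (n-BuLi, TMEDA) to give the 2-substituted allylic alcohol F4. Esterification with but-3-enoic acid (carbodiimide, no DMAP) would give the but-3-enoate F5. Ring-closing metathesis with a second-generation ruthenium benzylidene catalyst would give the β,γ-unsaturated δ-lactone F6, in which C3 and C6 are necessarily cis. Aminolysis with N,O-dimethylhydroxylamine hydrochloride and Me3Al would open it to the hydroxy N-methoxy-N-methylamide F7. PMB protection with 4-methoxybenzyl trichloroacetimidate and PPTS would give the PMB-protected amide F8, and DIBAL-H at −78 °C would give 11.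

**Step 4.** C4=C5 may migrate into conjugation with the aldehyde during acetal cleavage, or the acid may start cyclisation of the polyene.
Fallback, from 7 back to 11, with the aldehyde made by oxidation under neutral conditions: 7 would be olefinated with the ylide from [3-(tert-butyldimethylsilyloxy)propyl]triphenylphosphonium bromide to the PMB/TBS bis-ether F9. TBAF would give the homoallylic alcohol F10. Buffered oxidation with the triacetoxy periodinane (DMP, NaHCO3) would give 11.

## Further compounds

F1 | step 8 | methyl (3S,5Z,9E,13E)-3-(acetyloxy)-6-{[(4-methoxybenzyl)oxy]methyl}-10,14,18-trimethyl-2-methylidenenonadeca-5,9,13,17-tetraenoate | C=C(C(=O)OC)[C@@H](OC(C)=O)C/C=C(\COCc1ccc(OC)cc1)CC/C=C(\C)CC/C=C(\C)CCC=C(C)C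
F2 | step 8 | methyl (3R,5Z,9E,13E)-3-hydroxy-6-{[(4-methoxybenzyl)oxy]methyl}-10,14,18-trimethyl-2-methylidenenonadeca-5,9,13,17-tetraenoate | C=C(C(=O)OC)[C@H](O)C/C=C(\COCc1ccc(OC)cc1)CC/C=C(\C)CC/C=C(\C)CCC=C(C)C
F3 | step 8 | methyl (3R,5Z,9E,13E)-3-hydroxy-6-(hydroxymethyl)-10,14,18-trimethyl-2-methylidenenonadeca-5,9,13,17-tetraenoate | C=C(C(=O)OC)[C@H](O)C/C=C(\CO)CC/C=C(\C)CC/C=C(\C)CCC=C(C)C
F4 | step 3 | (5E,9E)-6,10,14-trimethyl-2-methylidenepentadeca-5,9,13-trien-1-ol | C=C(CO)CC/C=C(\C)CC/C=C(\C)CCC=C(C)C
F5 | step 3 | (5E,9E)-6,10,14-trimethyl-2-methylidenepentadeca-5,9,13-trien-1-yl but-3-enoate | C=CCC(=O)OCC(=C)CC/C=C(\C)CC/C=C(\C)CCC=C(C)C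
F6 | step 3 | 5-[(3E,7E)-4,8,12-trimethyltrideca-3,7,11-trien-1-yl]-3,6-dihydro-2H-pyran-2-one | O=C1CC=C(CC/C=C(\C)CC/C=C(\C)CCC=C(C)C)CO1
F7 | step 3 | (3Z,7E,11E)-4-(hydroxymethyl)-N-methoxy-N,8,12,16-tetramethylheptadeca-3,7,11,15-tetraenamide | CON(C)C(=O)C/C=C(\CO)CC/C=C(\C)CC/C=C(\C)CCC=C(C)C
F8 | step 3 | (3Z,7E,11E)-N-methoxy-4-{[(4-methoxybenzyl)oxy]methyl}-N,8,12,16-tetramethylheptadeca-3,7,11,15-tetraenamide | CON(C)C(=O)C/C=C(\COCc1ccc(OC)cc1)CC/C=C(\C)CC/C=C(\C)CCC=C(C)C
F9 | step 4 | tert-butyl{[(3Z,7E,11E)-4-{[(4-methoxybenzyl)oxy]methyl}-8,12,16-trimethylheptadeca-3,7,11,15-tetraen-1-yl]oxy}dimethylsilane | CC(C)(C)[Si](C)(C)OCC/C=C(\COCc1ccc(OC)cc1)CC/C=C(\C)CC/C=C(\C)CCC=C(C)C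
F10 | step 4 | (3Z,7E,11E)-4-{[(4-methoxybenzyl)oxy]methyl}-8,12,16-trimethylheptadeca-3,7,11,15-tetraen-1-ol | OCC/C=C(\COCc1ccc(OC)cc1)CC/C=C(\C)CC/C=C(\C)CCC=C(C)C
A1 | alternative 1 | methyl (3R)-3-hydroxy-2-methylidenehex-5-enoate | C=C(C(=O)OC)[C@H](O)CC=C
A2 | alternative 1 | (5E,9E)-2-(bromomethyl)-6,10,14-trimethylpentadeca-1,5,9,13-tetraene | C=C(CBr)CC/C=C(\C)CC/C=C(\C)CCC=C(C)C
A3 | alternative 1 | methyl (3R)-2-methylidene-3-{[(5E,9E)-6,10,14-trimethyl-2-methylidenepentadeca-5,9,13-trien-1-yl]oxy}hex-5-enoate | C=C(C(=O)OC)[C@@H](CC=C)OCC(=C)CC/C=C(\C)CC/C=C(\C)CCC=C(C)C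
A4 | alternative 2 | (6E,10E)-7,11,15-trimethyl-3-methylidenehexadeca-1,6,10,14-tetraene (β-springene) | C=CC(=C)CC/C=C(\C)CC/C=C(\C)CCC=C(C)C
A5 | alternative 2 | ethyl (2R)-4-[(3E,7E)-4,8,12-trimethyltrideca-3,7,11-trien-1-yl]-3,6-dihydro-2H-pyran-2-carboxylate | CCOC(=O)[C@H]1CC(CC/C=C(\C)CC/C=C(\C)CCC=C(C)C)=CCO1
A6 | alternative 3 | 2-ethenyl-2-[(3E,7E)-4,8,12-trimethyltrideca-3,7,11-trien-1-yl]oxirane (racemic) | C=CC1(CC/C=C(\C)CC/C=C(\C)CCC=C(C)C)CO1
A7 | alternative 3 | ethyl (2R)-5-[(3E,7E)-4,8,12-trimethyltrideca-3,7,11-trien-1-yl]-3,6-dihydro-2H-pyran-2-carboxylate | CCOC(=O)[C@H]1CC=C(CC/C=C(\C)CC/C=C(\C)CCC=C(C)C)CO1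
A8 | alternative 3 | 1-[(2R)-5-[(3E,7E)-4,8,12-trimethyltrideca-3,7,11-trien-1-yl]-3,6-dihydro-2H-pyran-2-yl]ethan-1-one | CC(=O)[C@H]1CC=C(CC/C=C(\C)CC/C=C(\C)CCC=C(C)C)CO1
A9 | alternative 3 | 1-[(2R)-5-[(3E,7E)-4,8,12-trimethyltrideca-3,7,11-trien-1-yl]-3,6-dihydro-2H-pyran-2-yl]ethenyl trifluoromethanesulfonate | C=C(OS(=O)(=O)C(F)(F)F)[C@H]1CC=C(CC/C=C(\C)CC/C=C(\C)CCC=C(C)C)CO1
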